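**Retrosynthetic overview**

- Target 20 is reached from phenol 18 by two finishing steps on ring B: O-prenylation at C6 and removal of the silyl group from the C2 CH2OH.
- The strategy rests on ring B. Numbered from the diaryl ether carbon C1 (CH2OH on C2, OMe on C4, O-prenyl on C6), it is a resorcinol monomethyl ether with the C4 and C6 oxygens meta to each other and the ether oxygen on C1. A vinylketene plus methoxyalkyne benzannulation delivers exactly this pattern, with C4-OMe and C6-OH already differentiated.
- Ring B is therefore built de novo from diazo enone 11 (supplying C1, C2, C3, C6 and the ring A oxygen) and methoxyethyne 13 (supplying C4, C5), forming bonds C2-C3, C3-C4, C5-C6 and C6-C1.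
- The diaryl ether oxygen is attached before ring B exists, as a vinyl aryl ether: 11 comes from enone 9 by diazo transfer, and 9 from phenol 3 plus β-bromo enone 8 by addition-elimination.
- Ring A is purchased as methyl 2,6-dihydroxy-4-methylbenzoate 1; ring B is the only ring formed, in step 8.

Key step: step 8

Assumption: the E enol ether geometry drawn for 8, 9 and 11 is the expected thermodynamic one; it is not carried into the product, because C1 becomes an aromatic carbon.

**Route**

Step 1
Reactants: 1 methyl 2,6-dihydroxy-4-methylbenzoate; 2 prenyl bromide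
Product: 3 methyl 2-hydroxy-4-methyl-6-[(3-methylbut-2-en-1-yl)oxy]benzoate
Conditions: 2 (1.0 equiv), K2CO3, acetone, rt
Reagents that add atoms: none
Why: Williamson etherification of a symmetrical diol, which should stop at the mono-ether because the remaining hydroxyl is held in a hydrogen bond to the ester carbonyl and is less nucleophilic.

Step 2
Reactants: 4 methyl vinyl ketone
Product: 5 3-(hydroxymethyl)but-3-en-2-one
Conditions: 37% aq. CH2O, DABCO (cat.), THF/H2O, rt
Reagents that add atoms: formaldehyde C=O
Why: Morita-Baylis-Hillman reaction, in which the DABCO-derived zwitterionic enolate adds to formaldehyde and the amine is then lost to restore the enone.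

Step 3
Reactants: 5 3-(hydroxymethyl)but-3-en-2-one
Product: 6 3-(tert-butyldimethylsilyloxymethyl)but-3-en-2-one
Conditions: TBSCl, imidazole, CH2Cl2, 0 °C to rt
Reagents that add atoms: tert-butyldimethylsilyl chloride CC(C)(C)[Si](C)(C)Cl
Why: Standard silylation of a primary allylic alcohol, which also stops the hydroxy enone from oligomerising.

Step 4
Reactants: 6 3-(tert-butyldimethylsilyloxymethyl)but-3-en-2-one
Product: 8 (E)-4-bromo-3-(tert-butyldimethylsilyloxymethyl)but-3-en-2-one, via vicinal dibromide 7 (not isolated)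
Conditions: Br2, CH2Cl2, −78 to 0 °C; then Et3N, 0 °C to rt
Reagents that add atoms: bromine BrBr
Why: Bromination-dehydrobromination of an α-substituted enone, as used to turn methacrylic acid derivatives into (E)-3-bromo-2-methylacrylates; the base should remove the more acidic hydrogen on the bromine-bearing carbon and expel the α-bromide to give the conjugated β-bromo enone.

Step 5
Reactants: 3 methyl 2-hydroxy-4-methyl-6-[(3-methylbut-2-en-1-yl)oxy]benzoate; 8 (E)-4-bromo-3-(tert-butyldimethylsilyloxymethyl)but-3-en-2-one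
Product: 9 methyl 2-{[(1E)-2-(tert-butyldimethylsilyloxymethyl)-3-oxobut-1-en-1-yl]oxy}-4-methyl-6-(prenyloxy)benzoate
Conditions: Cs2CO3, DMF, rt
Reagents that add atoms: none
Why: Nucleophilic vinylic substitution by addition-elimination, in which the phenoxide adds to the β-carbon of the bromo enone and the enolate expels bromide, so the hindered ether C-O bond is made at a vinylic carbon and no aryl halide coupling is needed.

Step 6
Reactants: 9 methyl 2-{[(1E)-2-(tert-butyldimethylsilyloxymethyl)-3-oxobut-1-en-1-yl]oxy}-4-methyl-6-(prenyloxy)benzoate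
Product: 11 methyl 2-{[(1E)-4-diazo-2-(tert-butyldimethylsilyloxymethyl)-3-oxobut-1-en-1-yl]oxy}-4-methyl-6-(prenyloxy)benzoate, via trifluoroacetyl diketone 10 (not isolated)
Conditions: LiN(SiMe3)2, THF, −78 °C; CF3CO2CH2CF3; cold 5% aq. HCl; then MsN3, Et3N, H2O, MeCN, rt
Reagents that add atoms: methanesulfonyl azide CS(=O)(=O)N=[N+]=[N-]; 2,2,2-trifluoroethyl trifluoroacetate O=C(OCC(F)(F)F)C(F)(F)F (its atoms are held only in intermediate 10)
Why: Detrifluoroacetylative diazo transfer, in which the kinetic methyl enolate is trifluoroacetylated (Claisen condensation) and the activated diketone undergoes Regitz transfer with loss of the trifluoroacetyl group, while the 2,6-disubstituted methyl benzoate and the silyl ether should be inert at −78 °C.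

Step 7
Reactants: 12 chloroacetaldehyde dimethyl acetal
Product: 13 methoxyethyne
Conditions: NaNH2 (3 equiv), liq. NH3, −33 °C; then aq. NH4Cl, −20 °C; distilled into cold CH2Cl2 and used as a solution
Reagents that add atoms: none
Why: Base-induced double elimination (loss of methanol, then of HCl through the 2-chlorovinyl ether) gives sodium methoxyacetylide, protonated on quench, which is the standard preparation of alkoxyethynes from chloroacetaldehyde acetals.

Step 8
Reactants: 11 methyl 2-{[(1E)-4-diazo-2-(tert-butyldimethylsilyloxymethyl)-3-oxobut-1-en-1-yl]oxy}-4-methyl-6-(prenyloxy)benzoate; 13 methoxyethyne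
Product: 18 methyl 2-[2-hydroxy-4-methoxy-6-(tert-butyldimethylsilyloxymethyl)phenoxy]-4-methyl-6-(prenyloxy)benzoate, via vinylketene 14 (not isolated), via cyclobutenone 15 (not isolated), via dienylketene 16 (not isolated), via cyclohexa-2,4-dienone 17 (not isolated)
Conditions: 13 (5 equiv), degassed CH2Cl2, hν (medium-pressure Hg lamp, Pyrex filter), 0-10 °C; then toluene, 80 °C
Reagents that add atoms: none
Why: Light expels N2 from 11 and the alkenyl group shifts to the carbene carbon (photochemical Wolff rearrangement, bond C2-C3) to give vinylketene 14, and the polarised ynol ether then adds across the ketene C=C in a [2+2] cycloaddition (bonds C5-C6 and C3-C4) to give cyclobutenone 15. Gentle heating opens 15 by four-electron electrocyclic cleavage to dienylketene 16, and ring B is closed by a six-electron disrotatory electrocyclisation that joins the ketene carbon C6 to the aryloxy-bearing terminus C1, after which dienone 17 tautomerises to the phenol. The closest known reaction type is the Danheiser benzannulation in its diazo ketone variant with alkoxy- and silyloxyalkynes. No stereocentre is formed, and the enol ether geometry of 11 is lost on aromatisation. The step needs regioselective cycloaddition, secured by the polarisation of methoxyethyne (its nucleophilic CH carbon bonds to the electrophilic ketene carbonyl carbon), which places OMe on C4 meta to the new C6 hydroxyl, and it needs chemoselectivity over the two prenyl alkenes, secured by the much higher reactivity of the ynol ether towards ketenes and its excess. The thermal stage is held at or below 80 °C so that the aryl prenyl ether of ring A does not undergo Claisen rearrangement.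

Step 9
Reactants: 18 methyl 2-[2-hydroxy-4-methoxy-6-(tert-butyldimethylsilyloxymethyl)phenoxy]-4-methyl-6-(prenyloxy)benzoate; 2 prenyl bromide
Product: 19 methyl 2-[4-methoxy-2-(prenyloxy)-6-(tert-butyldimethylsilyloxymethyl)phenoxy]-4-methyl-6-(prenyloxy)benzoate
Conditions: 2 (1.5 equiv), K2CO3, DMF, rt
Reagents that add atoms: none
Why: Williamson etherification of the single free phenol, which should outpace lactonisation onto the ring A ester because that ester is flanked by two ortho substituents.

Step 10
Reactants: 19 methyl 2-[4-methoxy-2-(prenyloxy)-6-(tert-butyldimethylsilyloxymethyl)phenoxy]-4-methyl-6-(prenyloxy)benzoate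
Product: 20 methyl 2-[2-(hydroxymethyl)-4-methoxy-6-(prenyloxy)phenoxy]-4-methyl-6-(prenyloxy)benzoate
Conditions: Bu4NF, AcOH, THF, 0 °C to rt
Reagents that add atoms: none
Why: Fluoride-mediated cleavage of the benzylic silyl ether, buffered with acetic acid so that no free alkoxide can attack the methyl ester, with the prenyl ethers untouched.

**Compound list**

1 | methyl 2,6-dihydroxy-4-methylbenzoate | COC(=O)c1c(O)cc(C)cc1O | starting material
2 | prenyl bromide (1-bromo-3-methylbut-2-ene) | CC(C)=CCBr | starting material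
3 | methyl 2-hydroxy-4-methyl-6-[(3-methylbut-2-en-1-yl)oxy]benzoate | COC(=O)c1c(O)cc(C)cc1OCC=C(C)C | intermediate
4 | methyl vinyl ketone | CC(=O)C=C | starting material
5 | 3-(hydroxymethyl)but-3-en-2-one | CC(=O)C(=C)CO | intermediate
6 | 3-(tert-butyldimethylsilyloxymethyl)but-3-en-2-one | CC(=O)C(=C)CO[Si](C)(C)C(C)(C)C | intermediate
7 | 3,4-dibromo-3-(tert-butyldimethylsilyloxymethyl)butan-2-one (racemic) | CC(=O)C(Br)(CBr)CO[Si](C)(C)C(C)(C)C | intermediate
8 | (E)-4-bromo-3-(tert-butyldimethylsilyloxymethyl)but-3-en-2-one | CC(=O)/C(CO[Si](C)(C)C(C)(C)C)=C/Br | intermediate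
9 | methyl 2-{[(1E)-2-(tert-butyldimethylsilyloxymethyl)-3-oxobut-1-en-1-yl]oxy}-4-methyl-6-(prenyloxy)benzoate | COC(=O)c1c(OCC=C(C)C)cc(C)cc1O/C=C(\CO[Si](C)(C)C(C)(C)C)C(C)=O | intermediate
10 | methyl 2-{[(1E)-2-(tert-butyldimethylsilyloxymethyl)-6,6,6-trifluoro-3,5-dioxohex-1-en-1-yl]oxy}-4-methyl-6-(prenyloxy)benzoate | COC(=O)c1c(OCC=C(C)C)cc(C)cc1O/C=C(\CO[Si](C)(C)C(C)(C)C)C(=O)CC(=O)C(F)(F)F | intermediate
11 | methyl 2-{[(1E)-4-diazo-2-(tert-butyldimethylsilyloxymethyl)-3-oxobut-1-en-1-yl]oxy}-4-methyl-6-(prenyloxy)benzoate | COC(=O)c1c(OCC=C(C)C)cc(C)cc1O/C=C(\CO[Si](C)(C)C(C)(C)C)C(=O)C=[N+]=[N-] | intermediate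
12 | chloroacetaldehyde dimethyl acetal | COC(OC)CCl | starting material
13 | methoxyethyne | COC#C | intermediate
14 | vinylketene: 4-aryloxy-3-(silyloxymethyl)buta-1,3-dien-1-one, aryloxy trans to the ketene carbon | COC(=O)c1c(OCC=C(C)C)cc(C)cc1O/C=C(\CO[Si](C)(C)C(C)(C)C)C=C=O | intermediate
15 | cyclobutenone: 4-[2-aryloxy-1-(silyloxymethyl)vinyl]-3-methoxycyclobut-2-en-1-one (racemic) | COC(=O)c1c(OCC=C(C)C)cc(C)cc1O/C=C(\CO[Si](C)(C)C(C)(C)C)C1C(=O)C=C1OC | intermediate
16 | dienylketene: 6-aryloxy-3-methoxy-5-(silyloxymethyl)hexa-1,3,5-trien-1-one, ketene and vinyl groups cis on the central double bond | O=C=C/C(OC)=C\C(CO[Si](C)(C)C(C)(C)C)=C\Oc1cc(C)cc(OCC=C(C)C)c1C(=O)OC | intermediate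
17 | cyclohexa-2,4-dienone: 6-aryloxy-3-methoxy-5-(silyloxymethyl)cyclohexa-2,4-dien-1-one (racemic) | COC(=O)c1c(OCC=C(C)C)cc(C)cc1OC1C(=O)C=C(OC)C=C1CO[Si](C)(C)C(C)(C)C | intermediate
18 | methyl 2-[2-hydroxy-4-methoxy-6-(tert-butyldimethylsilyloxymethyl)phenoxy]-4-methyl-6-(prenyloxy)benzoate | COC(=O)c1c(OCC=C(C)C)cc(C)cc1Oc1c(CO[Si](C)(C)C(C)(C)C)cc(OC)cc1O | intermediate
19 | methyl 2-[4-methoxy-2-(prenyloxy)-6-(tert-butyldimethylsilyloxymethyl)phenoxy]-4-methyl-6-(prenyloxy)benzoate | COC(=O)c1c(OCC=C(C)C)cc(C)cc1Oc1c(CO[Si](C)(C)C(C)(C)C)cc(OC)cc1OCC=C(C)C | intermediate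
20 | methyl 2-[2-(hydroxymethyl)-4-methoxy-6-(prenyloxy)phenoxy]-4-methyl-6-(prenyloxy)benzoate (CNP0561346.0) | COC(=O)c1c(OCC=C(C)C)cc(C)cc1Oc1c(CO)cc(OC)cc1OCC=C(C)C | target

**Step count**

Total: 10 steps. Longest linear sequence: 8 steps (steps 2, 3, 4, 5, 6, 8, 9, 10 from methyl vinyl ketone).

**Steps most likely to fail**

1. Step 8.
- What may go wrong: the aryl vinyl ether chromophore may compete for light and isomerise or fragment. The vinylketene may dimerise or acylate the product phenol before the volatile ynol ether captures it. The cyclobutenone may open only at temperatures where the prenyl ether rearranges.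
- Fallback: it sets out from phenol 3 and comes back at target 20. Ring B is taken as a preformed arene and the diaryl ether is made by Ullmann coupling.
- Commercial 3-hydroxy-5-methoxybenzaldehyde is acetylated (Ac2O, pyridine) to 3-formyl-5-methoxyphenyl acetate F1.
- F1 is brominated para to the methoxy group (Br2, NaOAc, AcOH) to 2-bromo-3-formyl-5-methoxyphenyl acetate F2.
- F2 is deacetylated (K2CO3, MeOH) to 2-bromo-3-hydroxy-5-methoxybenzaldehyde F3, which is prenylated with 2 (K2CO3, DMF) to 2-bromo-5-methoxy-3-(prenyloxy)benzaldehyde F4.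
- Copper-catalysed coupling of 3 with F4 (CuI, picolinic acid, K3PO4, DMSO, 90 °C), assisted by the ortho formyl group, should give methyl 2-[2-formyl-4-methoxy-6-(prenyloxy)phenoxy]-4-methyl-6-(prenyloxy)benzoate F5.
- NaBH4 in MeOH at 0 °C then reduces the aldehyde of F5 to 20.

2. Step 4.
- What may go wrong: dehydrobromination may run towards the silyloxymethyl arm and give a silyl enol ether. Traces of HBr may remove the silyl group. Enolisation of the methyl ketone may lead to Favorskii-type rearrangement.
- Fallback: it sets out from enone 6 and comes back at 9. The leaving group is installed through sulfur, where the direction of elimination is fixed by the acidic α-keto hydrogen.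
- Thiophenol with catalytic Et3N adds to 6 to give 4-(phenylsulfanyl)-3-(tert-butyldimethylsilyloxymethyl)butan-2-one F6.
- N-chlorosuccinimide in CCl4 chlorinates the carbon next to sulfur to give 4-chloro-4-(phenylsulfanyl)-3-(tert-butyldimethylsilyloxymethyl)butan-2-one F7.
- F7 loses HCl (Et3N) to give (E)-4-(phenylsulfanyl)-3-(tert-butyldimethylsilyloxymethyl)but-3-en-2-one F8.
- mCPBA (2.2 equiv, CH2Cl2) oxidises F8 to (E)-4-(benzenesulfonyl)-3-(tert-butyldimethylsilyloxymethyl)but-3-en-2-one F9.
- Phenol 3 with Cs2CO3 in DMF then displaces benzenesulfinate from F9 by addition-elimination to give 9.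

3. Step 6.
- What may go wrong: the amide base, or triethylamine and water in the second stage, may attack the vinylogous ester carbon and expel the ring A phenoxide. Acylation of the enolate may occur on oxygen. Cleavage of the trifluoroacetyl group may be incomplete.
- Fallback: it sets out from bromo enone 8 and comes back at 11. The diazo group is installed before the aryl ether, so the sensitive vinylogous aryl ester never meets the strong base.
- The same sequence on 8 (LiN(SiMe3)2, CF3CO2CH2CF3; then MsN3, Et3N, H2O, MeCN) should give (E)-1-bromo-2-(tert-butyldimethylsilyloxymethyl)-6,6,6-trifluorohex-1-ene-3,5-dione F10 and from it (E)-4-bromo-1-diazo-3-(tert-butyldimethylsilyloxymethyl)but-3-en-2-one F11.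
- Phenol 3 with K2CO3 in DMF at rt then displaces bromide from F11 by addition-elimination to give 11.

**Further compounds**

F1 | step 8 | 3-formyl-5-methoxyphenyl acetate | CC(=O)Oc1cc(OC)cc(C=O)c1
F2 | step 8 | 2-bromo-3-formyl-5-methoxyphenyl acetate | CC(=O)Oc1cc(OC)cc(C=O)c1Br
F3 | step 8 | 2-bromo-3-hydroxy-5-methoxybenzaldehyde | O=Cc1cc(OC)cc(O)c1Br
F4 | step 8 | 2-bromo-5-methoxy-3-[(3-methylbut-2-en-1-yl)oxy]benzaldehyde | O=Cc1cc(OC)cc(OCC=C(C)C)c1Br
F5 | step 8 | methyl 2-[2-formyl-4-methoxy-6-(prenyloxy)phenoxy]-4-methyl-6-(prenyloxy)benzoate | COC(=O)c1c(OCC=C(C)C)cc(C)cc1Oc1c(C=O)cc(OC)cc1OCC=C(C)C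
F6 | step 4 | 4-(phenylsulfanyl)-3-(tert-butyldimethylsilyloxymethyl)butan-2-one (racemic) | CC(=O)C(CSc1ccccc1)CO[Si](C)(C)C(C)(C)C
F7 | step 4 | 4-chloro-4-(phenylsulfanyl)-3-(tert-butyldimethylsilyloxymethyl)butan-2-one | CC(=O)C(C(Cl)Sc1ccccc1)CO[Si](C)(C)C(C)(C)C
F8 | step 4 | (E)-4-(phenylsulfanyl)-3-(tert-butyldimethylsilyloxymethyl)but-3-en-2-one | CC(=O)/C(CO[Si](C)(C)C(C)(C)C)=C/Sc1ccccc1
F9 | step 4 | (E)-4-(benzenesulfonyl)-3-(tert-butyldimethylsilyloxymethyl)but-3-en-2-one | CC(=O)/C(CO[Si](C)(C)C(C)(C)C)=C/S(=O)(=O)c1ccccc1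
F10 | step 6 | (E)-1-bromo-2-(tert-butyldimethylsilyloxymethyl)-6,6,6-trifluorohex-1-ene-3,5-dione | FC(F)(F)C(=O)CC(=O)/C(CO[Si](C)(C)C(C)(C)C)=C/Br
F11 | step 6 | (E)-4-bromo-1-diazo-3-(tert-butyldimethylsilyloxymethyl)but-3-en-2-one | [N-]=[N+]=CC(=O)/C(CO[Si](C)(C)C(C)(C)C)=C/Br
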